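**Retrosynthetic overview**

1. Feature: the only ring is the oxolane O1/C11/C12/C13/C14, with O1 on C11 beside the oxygenated exocyclic C10 (C1 = vinyl CH2, C19 = pentyl CH3). Moving O1 back from C11 to C10 gives a pyran whose C10–C14, O1 and C13 oxygen are those of a furfural-derived Achmatowicz pyranone.
2. Late disconnections: C13 silyl ether, C10 stearate, C10 carbinol (Felkin–Anh reduction of the C10 ketone), ketone from its dimethyl ketal.
3. Key disconnection: O1–C11, made by oxidative 1,2-shift of O1 from C10 to C11 in a 6-(non-8-enyl)-3,4-dihydro-2H-pyran (pyran to oxolane contraction).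
4. The dihydropyran comes from a δ-lactone enol phosphate and nona-1,8-diene (B-alkyl Suzuki, C9–C10). The lactone comes from furfural and pentylmagnesium bromide (C14–C15), kinetic resolution and Achmatowicz ring expansion.
5. Ring order: furan, then six-membered pyran (step 3), then oxolane (step 12).

Key step: step 12

Remark (numbering): carbons are C1 (vinyl CH2) to C19 along the chain; the ring oxygen O1 lies between C11 and C14.
Remark (assumption on the chemistry): a δ-lactone with a free C13 hydroxyl is expected to undergo acyl shift to the γ-lactone, so the C13 ketone is reduced and silylated at the methyl acetal stage and the lactone is unveiled afterwards.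

**Route**

Step 1
Reactants: 1 1-bromopentane; 2 furfural (furan-2-carbaldehyde)
Product: 4 rac-1-(furan-2-yl)hexan-1-ol, via pentylmagnesium bromide 3 (not isolated)
Conditions: Mg, THF, 40 °C; then 2, 0 °C; aq. NH4Cl work-up
Reagents that add atoms: none
Why: Grignard addition to the aldehyde forms C14–C15; the racemate is resolved in the next step, so no stereocontrol is needed here.

Step 2
Reactants: 4 rac-1-(furan-2-yl)hexan-1-ol
Product: 5 (1S)-1-(furan-2-yl)hexan-1-ol
Conditions: Ti(OiPr)4 (0.2 equiv), D-(−)-diisopropyl tartrate (0.24 equiv), t-BuOOH (0.6 equiv), 4 Å molecular sieves, CH2Cl2, −20 °C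
Reagents that add atoms: none
Why: Sharpless kinetic resolution of a 2-furyl carbinol: the titanium D-(−)-tartrate peroxide complex should oxidise the (R)-carbinol fast to its pyranone and leave the (S)-carbinol, which fixes C14.

Step 3
Reactants: 5 (1S)-1-(furan-2-yl)hexan-1-ol
Product: 6 (2S)-6-hydroxy-2-pentyl-2H-pyran-3(6H)-one (mixture of C6 epimers)
Conditions: NBS, NaHCO3, NaOAc, THF/H2O (4:1), 0 °C
Reagents that add atoms: water, O
Why: Achmatowicz oxidative ring expansion: bromination and hydrolysis open the furan to the ene-dione and the carbinol oxygen (future O1) closes onto C10 to give the six-membered lactol enone, with C14 untouched.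

Step 4
Reactants: 6 (2S)-6-hydroxy-2-pentyl-2H-pyran-3(6H)-one
Product: 7 (2S)-6-methoxy-2-pentyl-2H-pyran-3(6H)-one (mixture of C6 epimers, 2,6-trans expected to prevail)
Conditions: HC(OMe)3, BF3·OEt2 (cat.), Et2O, 0 °C
Reagents that add atoms: trimethyl orthoformate, COC(OC)OC
Why: Acid-catalysed acetalisation of the lactol through the C10 oxocarbenium ion caps C10 without an acyl group; the C10 configuration is of no consequence because C10 becomes sp2 in step 9.

Step 5
Reactants: 7 (2S)-6-methoxy-2-pentyl-2H-pyran-3(6H)-one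
Product: 8 (2S)-6-methoxy-2-pentyloxan-3-one
Conditions: H2 (1 atm), 10% Pd/C, EtOAc, rt
Reagents that add atoms: none
Why: Heterogeneous catalytic hydrogenation of the enone C11=C12 bond, placed here because the terminal alkene is not yet in the molecule.

Step 6
Reactants: 8 (2S)-6-methoxy-2-pentyloxan-3-one
Product: 9 (2S,3S)-6-methoxy-2-pentyloxan-3-ol
Conditions: LiBH(s-Bu)3, THF, −78 °C; then H2O
Reagents that add atoms: none
Why: Diastereoselective ketone reduction by a bulky trialkylborohydride: hydride should enter along the equatorial trajectory of the chair with equatorial pentyl and give the axial C13 alcohol cis to the pentyl group (13S).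

Step 7
Reactants: 9 (2S,3S)-6-methoxy-2-pentyloxan-3-ol
Product: 10 tert-butyl{[(2S,3S)-6-methoxy-2-pentyloxan-3-yl]oxy}dimethylsilane
Conditions: TBSCl, imidazole, DMF, rt to 40 °C
Reagents that add atoms: tert-butyldimethylsilyl chloride (TBSCl), CC(C)(C)[Si](C)(C)Cl
Why: Imidazole-promoted silylation of the secondary alcohol; the chloride is used because a silyl triflate with a pyridine base would activate the methyl acetal.

Step 8
Reactants: 10 tert-butyl{[(2S,3S)-6-methoxy-2-pentyloxan-3-yl]oxy}dimethylsilane
Product: 11 (5S,6S)-5-(tert-butyldimethylsilyloxy)-6-pentyloxan-2-ol (mixture of C2 epimers)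
Conditions: AcOH/THF/H2O (3:1:1), rt to 40 °C
Reagents that add atoms: water, O
Why: Acid hydrolysis of a 2-alkoxyoxane acetal without neighbouring electron-withdrawing groups, which is far more labile than the hindered secondary silyl ether.

Step 9
Reactants: 11 (5S,6S)-5-(tert-butyldimethylsilyloxy)-6-pentyloxan-2-ol
Product: 12 (5S,6S)-5-(tert-butyldimethylsilyloxy)-6-pentyloxan-2-one
Conditions: PhI(OAc)2 (1.2 equiv), TEMPO (0.1 equiv), CH2Cl2, rt
Reagents that add atoms: none
Why: Oxoammonium-mediated oxidation of the lactol to the δ-lactone under neutral conditions; with the C13 oxygen silylated no acyl shift to a γ-lactone can occur.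

Step 10
Reactants: 12 (5S,6S)-5-(tert-butyldimethylsilyloxy)-6-pentyloxan-2-one
Product: 13 (2S,3S)-3-(tert-butyldimethylsilyloxy)-2-pentyl-3,4-dihydro-2H-pyran-6-yl diphenyl phosphate
Conditions: KN(SiMe3)2, (PhO)2P(O)Cl, THF/HMPA (10:1), −78 °C; rapid filtration through Et3N-deactivated silica
Reagents that add atoms: diphenyl chlorophosphate, O=P(Cl)(Oc1ccccc1)Oc1ccccc1
Why: O-Phosphorylation of the lactone potassium enolate gives the ketene acetal phosphate, the electrophile for cross-coupling; C11 is the only enolisable position.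

Step 11
Reactants: 13 (2S,3S)-3-(tert-butyldimethylsilyloxy)-2-pentyl-3,4-dihydro-2H-pyran-6-yl diphenyl phosphate; 14 nona-1,8-diene
Product: 16 (2S,3S)-3-(tert-butyldimethylsilyloxy)-6-(non-8-enyl)-2-pentyl-3,4-dihydro-2H-pyran, via 9-(non-8-enyl)-9-borabicyclo[3.3.1]nonane 15 (not isolated)
Conditions: 14 (3 equiv), 9-BBN, THF, 0 °C to rt, excess diene removed in vacuo; then 13, 3 M aq. Cs2CO3, PdCl2(dppf) (5 mol%), DMF, rt to 50 °C; Et3N-deactivated silica
Reagents that add atoms: none
Why: B-alkyl Suzuki–Miyaura coupling: anti-Markovnikov monohydroboration of the diene (used in excess) gives the primary alkylborane, which couples with the enol phosphate under zerovalent palladium generated from PdCl2(dppf) to form C9–C10.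

Step 12
Reactants: 16 (2S,3S)-3-(tert-butyldimethylsilyloxy)-6-(non-8-enyl)-2-pentyl-3,4-dihydro-2H-pyran
Product: 17 (2R,4S,5S)-4-(tert-butyldimethylsilyloxy)-2-(1,1-dimethoxydec-9-enyl)-5-pentyloxolane
Conditions: PhI(OAc)2 (1.2 equiv), anhydrous MeOH, 4 Å molecular sieves, 0 °C to rt
Reagents that add atoms: methanol, CO
Why: Oxidative 1,2-oxygen shift of a cyclic enol ether by trivalent iodine: the iodane attacks the nucleophilic enol ether carbon C11 while methanol caps the oxocarbenium ion at C10, and in the chair with equatorial pentyl the C11–iodane bond is equatorial and anti-periplanar to C10–O1, so O1 migrates to C11 as PhI leaves and methanol traps the methoxy-stabilised C10 cation as the dimethyl ketal. The closest known reaction type is the ring contraction of glycals and 3,4-dihydro-2H-pyrans to 2,5-anhydro aldose or tetrahydrofurfural acetals with trivalent iodine or trivalent thallium oxidants; here C10 carries the nonenyl chain, which should stabilise the cation further and gives a ketal in place of an acetal. The oxolane (O1, C11, C12, C13, C14) is closed by intramolecular backside displacement at C11 by O1, a 1,2-shift through an O1-bridged transition state (5-exo-tet when counted along O1–C14–C13–C12–C11), which forms O1–C11. C11 (R) is set by the face of iodane attack: the pseudo-axial C13 silyl ether shields the face syn to it, the iodane should add anti to it and trans to the pentyl group, and inversion by O1 then places C10 trans to the pentyl group. The step needs chemoselectivity for the enol ether over the terminal alkene, which the much higher nucleophilicity of the trisubstituted enol ether secures, and no acid activator is added so that the monosubstituted alkene and the silyl ether are left alone.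

Step 13
Reactants: 17 (2R,4S,5S)-4-(tert-butyldimethylsilyloxy)-2-(1,1-dimethoxydec-9-enyl)-5-pentyloxolane
Product: 18 1-[(2R,4S,5S)-4-(tert-butyldimethylsilyloxy)-5-pentyloxolan-2-yl]dec-9-en-1-one
Conditions: PPTS (cat.), acetone/H2O (10:1), 40–50 °C
Reagents that add atoms: water, O
Why: Acid-catalysed ketal hydrolysis under pyridinium buffering, mild enough to keep the secondary silyl ether and to avoid enolisation at C11.

Step 14
Reactants: 18 1-[(2R,4S,5S)-4-(tert-butyldimethylsilyloxy)-5-pentyloxolan-2-yl]dec-9-en-1-one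
Product: 19 (1R)-1-[(2R,4S,5S)-4-(tert-butyldimethylsilyloxy)-5-pentyloxolan-2-yl]dec-9-en-1-ol
Conditions: LiBH(s-Bu)3, THF, −78 °C; then H2O
Reagents that add atoms: none
Why: Felkin–Anh reduction of an α-alkoxy ketone by a bulky, poorly chelating hydride: with C11–O1 anti to the incoming hydride and attack past C11–H, the threo (10R) alcohol should form.

Step 15
Reactants: 19 (1R)-1-[(2R,4S,5S)-4-(tert-butyldimethylsilyloxy)-5-pentyloxolan-2-yl]dec-9-en-1-ol; 20 stearic acid (octadecanoic acid)
Product: 21 (1R)-1-[(2R,4S,5S)-4-(tert-butyldimethylsilyloxy)-5-pentyloxolan-2-yl]dec-9-en-1-yl octadecanoate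
Conditions: DCC, DMAP (cat.), CH2Cl2, rt
Reagents that add atoms: none
Why: Steglich esterification of the only free hydroxyl; the C10 configuration is retained because the C10–O bond is not broken.

Step 16
Reactants: 21 (1R)-1-[(2R,4S,5S)-4-(tert-butyldimethylsilyloxy)-5-pentyloxolan-2-yl]dec-9-en-1-yl octadecanoate
Product: 22 (1R)-1-[(2R,4S,5S)-4-hydroxy-5-pentyloxolan-2-yl]dec-9-en-1-yl octadecanoate (CNP0342202.1)
Conditions: HF·pyridine, pyridine/THF, 0 °C to rt
Reagents that add atoms: none
Why: Fluoride cleavage of the silyl ether under weakly acidic conditions, which should leave the stearate in place (no basic alkoxide, and the trans-disposed C10 and C13 oxygens disfavour acyl migration) and the terminal alkene untouched.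

**Compound list**

1 | 1-bromopentane | CCCCCBr | starting material
2 | furfural | O=Cc1ccco1 | starting material
3 | pentylmagnesium bromide | CCCCC[Mg]Br | intermediate
4 | rac-1-(furan-2-yl)hexan-1-ol | CCCCCC(O)c1ccco1 | intermediate
5 | (1S)-1-(furan-2-yl)hexan-1-ol | CCCCC[C@H](O)c1ccco1 | intermediate
6 | (2S)-6-hydroxy-2-pentyl-2H-pyran-3(6H)-one (C6 epimers) | OC1C=CC(=O)[C@H](CCCCC)O1 | intermediate
7 | (2S)-6-methoxy-2-pentyl-2H-pyran-3(6H)-one (C6 epimers) | COC1C=CC(=O)[C@H](CCCCC)O1 | intermediate
8 | (2S)-6-methoxy-2-pentyloxan-3-one (C6 epimers) | COC1CCC(=O)[C@H](CCCCC)O1 | intermediate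
9 | (2S,3S)-6-methoxy-2-pentyloxan-3-ol (C6 epimers) | COC1CC[C@H](O)[C@H](CCCCC)O1 | intermediate
10 | tert-butyl{[(2S,3S)-6-methoxy-2-pentyloxan-3-yl]oxy}dimethylsilane (C6 epimers) | COC1CC[C@H](O[Si](C)(C)C(C)(C)C)[C@H](CCCCC)O1 | intermediate
11 | (5S,6S)-5-(tert-butyldimethylsilyloxy)-6-pentyloxan-2-ol (C2 epimers) | OC1CC[C@H](O[Si](C)(C)C(C)(C)C)[C@H](CCCCC)O1 | intermediate
12 | (5S,6S)-5-(tert-butyldimethylsilyloxy)-6-pentyloxan-2-one | O=C1CC[C@H](O[Si](C)(C)C(C)(C)C)[C@H](CCCCC)O1 | intermediate
13 | (2S,3S)-3-(tert-butyldimethylsilyloxy)-2-pentyl-3,4-dihydro-2H-pyran-6-yl diphenyl phosphate | O=P(Oc1ccccc1)(Oc1ccccc1)OC2=CC[C@H](O[Si](C)(C)C(C)(C)C)[C@H](CCCCC)O2 | intermediate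
14 | nona-1,8-diene | C=CCCCCCC=C | starting material
15 | 9-(non-8-enyl)-9-borabicyclo[3.3.1]nonane | C=CCCCCCCCB1C2CCCC1CCC2 | intermediate
16 | (2S,3S)-3-(tert-butyldimethylsilyloxy)-6-(non-8-enyl)-2-pentyl-3,4-dihydro-2H-pyran | C=CCCCCCCCC1=CC[C@H](O[Si](C)(C)C(C)(C)C)[C@H](CCCCC)O1 | intermediate
17 | (2R,4S,5S)-4-(tert-butyldimethylsilyloxy)-2-(1,1-dimethoxydec-9-enyl)-5-pentyloxolane | C=CCCCCCCCC(OC)(OC)[C@H]1C[C@H](O[Si](C)(C)C(C)(C)C)[C@H](CCCCC)O1 | intermediate
18 | 1-[(2R,4S,5S)-4-(tert-butyldimethylsilyloxy)-5-pentyloxolan-2-yl]dec-9-en-1-one | C=CCCCCCCCC(=O)[C@H]1C[C@H](O[Si](C)(C)C(C)(C)C)[C@H](CCCCC)O1 | intermediate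
19 | (1R)-1-[(2R,4S,5S)-4-(tert-butyldimethylsilyloxy)-5-pentyloxolan-2-yl]dec-9-en-1-ol | C=CCCCCCCC[C@@H](O)[C@H]1C[C@H](O[Si](C)(C)C(C)(C)C)[C@H](CCCCC)O1 | intermediate
20 | stearic acid | CCCCCCCCCCCCCCCCCC(=O)O | starting material
21 | (1R)-1-[(2R,4S,5S)-4-(tert-butyldimethylsilyloxy)-5-pentyloxolan-2-yl]dec-9-en-1-yl octadecanoate | C=CCCCCCCC[C@@H](OC(=O)CCCCCCCCCCCCCCCCC)[C@H]1C[C@H](O[Si](C)(C)C(C)(C)C)[C@H](CCCCC)O1 | intermediate
22 | (1R)-1-[(2R,4S,5S)-4-hydroxy-5-pentyloxolan-2-yl]dec-9-en-1-yl octadecanoate | C=CCCCCCCC[C@@H](OC(=O)CCCCCCCCCCCCCCCCC)[C@H]1C[C@H](O)[C@H](CCCCC)O1 | target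

**Step count and risk**

Total step count: 16. Longest linear sequence: 16 steps (from furfural and 1-bromopentane to 22; nona-1,8-diene and stearic acid enter as purchased side inputs).

Steps most likely to fail:

1. Step 12. Methanol may capture the iodane adduct at C11 (α-methoxylation), or plain acid-catalysed methanol addition to the enol ether may outrun the 1,2-oxygen shift. The iodane may also be delivered to the face syn to the silyl ether, which would lead to the 2,5-cis oxolane. Fallback from 16, returning at 17, by a stepwise contraction. Epoxidation of the enol ether in methanol (mCPBA, NaHCO3, MeOH, −40 °C, the enol ether reacting well before the terminal alkene), with opening of the epoxide by methanol at C10, should give the hydroxy ketal (3S,5S,6S)-5-(tert-butyldimethylsilyloxy)-2-methoxy-2-(non-8-enyl)-6-pentyloxan-3-ol F1. Its C11 epimers are separable at this stage. Triflation (Tf2O, pyridine, CH2Cl2, −30 °C) gives the equatorial sulfonate (3S,5S,6S)-5-(tert-butyldimethylsilyloxy)-2-methoxy-2-(non-8-enyl)-6-pentyloxan-3-yl trifluoromethanesulfonate F2. Warming F2 in methanol with 2,6-lutidine should let O1 displace the triflate with inversion, the known contraction of pyranoside 2-sulfonates with an equatorial leaving group, to give 17.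

2. Step 11. The diene may be hydroborated twice, the ketene acetal phosphate may hydrolyse before coupling, or the acid-labile enol ether may be protonated during isolation. Fallback from 12, returning at 16. Non-8-enylmagnesium bromide F3 (from purchased 9-bromonon-1-ene, C=CCCCCCCCBr, and Mg in THF) is added to lactone 12 at −78 °C to give the hemiketal (5S,6S)-5-(tert-butyldimethylsilyloxy)-2-(non-8-enyl)-6-pentyloxan-2-ol F4. Dehydration (MsCl, Et3N, CH2Cl2, 0 °C to rt, then a trace of PPTS in toluene to equilibrate any exocyclic isomer to the more stable endocyclic enol ether) returns 16.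

3. Step 14. Lithium chelation between the carbonyl oxygen and O1 may erode the Felkin–Anh preference and give the erythro alcohol. Fallback from 18, returning at 19. Chelation-controlled reduction (Zn(BH4)2, Et2O, −30 °C) is used deliberately to give the erythro alcohol (1S)-1-[(2R,4S,5S)-4-(tert-butyldimethylsilyloxy)-5-pentyloxolan-2-yl]dec-9-en-1-ol F5. Mitsunobu inversion (4-nitrobenzoic acid, PPh3, DIAD, toluene, 0 °C to rt) gives (1R)-1-[(2R,4S,5S)-4-(tert-butyldimethylsilyloxy)-5-pentyloxolan-2-yl]dec-9-en-1-yl 4-nitrobenzoate F6, and methanolysis (K2CO3, MeOH, rt) releases 19.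

Further compounds
F1 | step 12 | (3S,5S,6S)-5-(tert-butyldimethylsilyloxy)-2-methoxy-2-(non-8-enyl)-6-pentyloxan-3-ol (C2 configuration not defined) | C=CCCCCCCCC1(OC)[C@@H](O)C[C@H](O[Si](C)(C)C(C)(C)C)[C@H](CCCCC)O1
F2 | step 12 | (3S,5S,6S)-5-(tert-butyldimethylsilyloxy)-2-methoxy-2-(non-8-enyl)-6-pentyloxan-3-yl trifluoromethanesulfonate (C2 configuration not defined) | C=CCCCCCCCC1(OC)[C@@H](OS(=O)(=O)C(F)(F)F)C[C@H](O[Si](C)(C)C(C)(C)C)[C@H](CCCCC)O1
F3 | step 11 | non-8-enylmagnesium bromide | C=CCCCCCCC[Mg]Br
F4 | step 11 | (5S,6S)-5-(tert-butyldimethylsilyloxy)-2-(non-8-enyl)-6-pentyloxan-2-ol (C2 epimers) | C=CCCCCCCCC1(O)CC[C@H](O[Si](C)(C)C(C)(C)C)[C@H](CCCCC)O1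
F5 | step 14 | (1S)-1-[(2R,4S,5S)-4-(tert-butyldimethylsilyloxy)-5-pentyloxolan-2-yl]dec-9-en-1-ol | C=CCCCCCCC[C@H](O)[C@H]1C[C@H](O[Si](C)(C)C(C)(C)C)[C@H](CCCCC)O1
F6 | step 14 | (1R)-1-[(2R,4S,5S)-4-(tert-butyldimethylsilyloxy)-5-pentyloxolan-2-yl]dec-9-en-1-yl 4-nitrobenzoate | C=CCCCCCCC[C@@H](OC(=O)c2ccc(cc2)[N+](=O)[O-])[C@H]1C[C@H](O[Si](C)(C)C(C)(C)C)[C@H](CCCCC)O1
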